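**Retrosynthetic overview**

- The C2–C1' bond (pyranone C2 to B-ring C1') is cut. The B ring comes from unfunctionalised 1,2,4,5-tetramethoxybenzene, the A/C part from an o-hydroxyacetophenone.
- C ring: DMF-DMA brings in C2 as a one-carbon unit (C2–C3), O1–C2 closes the pyranone, and the same flask then forms C2–C1' by Pd(II)-catalysed twofold C–H coupling; three components are joined in one operation.
- Enabling feature: C1' lies between the methoxy-bearing C2' and C6' of a ring whose only two C–H bonds (C1'–H and C4'–H) are equivalent, so the arene needs no activating group and offers no regiochemical choice. C2 is the β-carbon of the C2=C3–C4=O enone next to O1, which is where an aryl–Pd species adds.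
- A ring: the acetyl group is placed between the two oxygen substituents of 3,4-dimethoxyphenol by acetal-directed ortho-lithiation, which fixes the 5,6-dimethoxy/O1 pattern.
- Ring order: the A and B rings are bought as benzenes; the pyranone C ring is the only ring formed, and it is formed in the key step.

Key step: step 3

Remark on the chemistry: the target has no stereocentre, and because the B ring is symmetric about its C1'–C4' axis it has no axial chirality either; it is achiral, so no enantiocontrol is needed.

**Route**

Step 1
Reactants: 1 3,4-dimethoxyphenol
Product: 2 1,2-dimethoxy-4-(methoxymethoxy)benzene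
Conditions: NaH, MOMCl, THF–DMF, 0 °C → rt
Reagents that add atoms: chloromethyl methyl ether, COCCl
Why: Williamson-type O-alkylation, in which the sodium phenoxide should displace chloride from the highly electrophilic α-chloro ether and give the acetal that later directs metalation; no stereocentre is formed.

Step 2
Reactants: 2 1,2-dimethoxy-4-(methoxymethoxy)benzene; 3 N-methoxy-N-methylacetamide
Product: 6 1-(6-hydroxy-2,3-dimethoxyphenyl)ethan-1-one, via aryllithium 4 (not isolated), via MOM ketone 5 (not isolated)
Conditions: n-BuLi (1.1 equiv), THF, 0 °C → rt; 3, −78 → 0 °C; then 3 M HCl, MeOH, 50 °C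
Reagents that add atoms: none
Why: Directed ortho-metalation, Weinreb ketone synthesis and acetal hydrolysis in one flask: the C–H between the OMOM and OMe groups is the only one flanked by two coordinating oxygens and should be lithiated selectively, the chelated tetrahedral adduct of 3 prevents over-addition, and the acidic methanolic quench should release the hydrogen-bonded ortho-hydroxy ketone; no stereocentre is formed.

Step 3
Reactants: 6 1-(6-hydroxy-2,3-dimethoxyphenyl)ethan-1-one; 7 N,N-dimethylformamide dimethyl acetal; 8 1,2,4,5-tetramethoxybenzene
Product: 11 5,6-dimethoxy-2-(2,3,5,6-tetramethoxyphenyl)-4H-chromen-4-one (5,6,2',3',5',6'-hexamethoxyflavone), via enaminone 9 (not isolated), via chromone 10 (not isolated)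
Conditions: (i) 7 (1.5 equiv), PhMe, 100 °C, then volatiles removed; (ii) same flask: 8 (5 equiv), Pd(OAc)2 (10 mol %), AgOAc (3 equiv), CsOPiv (0.3 equiv), PivOH, 110 °C
Reagents that add atoms: none
Why: Proposed new method: the methyl ketone should condense with the amide acetal to enaminone 9 (loss of two MeOH), which in hot pivalic acid should close the pyranone ring by 6-endo-trig oxa-Michael addition of the phenol oxygen to the enaminone β-carbon followed by β-elimination of dimethylamine (O1–C2 bond), giving chromone 10. Pd(II) pivalate should then metalate 8 by concerted metalation–deprotonation, the aryl–Pd species should add across C2=C3 with the aryl group going to C2 and Pd to C3, and after C-/O-enolate equilibration β-hydride elimination should release the flavone while Ag(I) reoxidises Pd(0). The closest known reaction types are the Pd(II)/Ag(I)-mediated twofold C–H (Fujiwara–Moritani-type) C2-arylation of chromones with simple arenes and the DMF-DMA enaminone/chromone annulation of o-hydroxyacetophenones; the new element is running them as one three-component sequence that forms C2–C3, O1–C2 and C2–C1' in a single flask. No stereocentre is formed. The step needs arylation at C2 and not at C3, which the enone polarisation secures (aryl to the β-carbon, Pd to the α-carbon as an enolate), and it needs one arene regiochemistry, which is given because both C–H bonds of 8 are equivalent and each sits between two methoxy groups, the most acidic arene position. Mono-arylation should be favoured by the excess of 8 and by the electron-withdrawing chromonyl group on the product ring, and methanol is removed before stage (ii) so that it cannot reduce Pd(II).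

**Compound list**

1 | 3,4-dimethoxyphenol | COc1ccc(O)cc1OC | starting material
2 | 1,2-dimethoxy-4-(methoxymethoxy)benzene | COCOc1ccc(OC)c(OC)c1 | intermediate
3 | N-methoxy-N-methylacetamide | CC(=O)N(C)OC | starting material
4 | [2,3-dimethoxy-6-(methoxymethoxy)phenyl]lithium | [Li]c1c(OCOC)ccc(OC)c1OC | intermediate
5 | 1-[2,3-dimethoxy-6-(methoxymethoxy)phenyl]ethan-1-one | CC(=O)c1c(OCOC)ccc(OC)c1OC | intermediate
6 | 1-(6-hydroxy-2,3-dimethoxyphenyl)ethan-1-one | CC(=O)c1c(O)ccc(OC)c1OC | intermediate
7 | N,N-dimethylformamide dimethyl acetal | COC(OC)N(C)C | starting material
8 | 1,2,4,5-tetramethoxybenzene | COc1cc(OC)c(OC)cc1OC | starting material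
9 | (E)-3-(dimethylamino)-1-(6-hydroxy-2,3-dimethoxyphenyl)prop-2-en-1-one | CN(C)/C=C/C(=O)c1c(O)ccc(OC)c1OC | intermediate
10 | 5,6-dimethoxy-4H-chromen-4-one | COc1ccc2occc(=O)c2c1OC | intermediate
11 | 5,6-dimethoxy-2-(2,3,5,6-tetramethoxyphenyl)-4H-chromen-4-one | COc1cc(OC)c(OC)c(-c2cc(=O)c3c(OC)c(OC)ccc3o2)c1OC | target

**Step count and risks**

Total step count: 3. Longest linear sequence: 3 steps (1 → 2 → 6 → 11).

Steps most likely to fail:

1. Step 3 (Proposed new method). The C–H palladation of the doubly ortho-flanked arene position may be slow or unselective, so that arene homocoupling, precipitation of palladium before coupling, or a second arylation of the product ring competes. The dimethylammonium pivalate formed in the flask may also slow the catalyst. The fallback uses known chemistry and sets out from 6 and 8: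
   - Compound 6 is converted with 7 and then HCl (CH2Cl2, rt) through enaminone 9 into chromone 10, which is now isolated.
   - Compound 8 is lithiated at its C–H between two methoxy groups (n-BuLi, THF, 0 °C) to (2,3,5,6-tetramethoxyphenyl)lithium F1 and carboxylated with CO2 to 2,3,5,6-tetramethoxybenzoic acid F2.
   - Chromone 10 and F2 are joined by a Pd(II)-catalysed decarboxylative Heck-type arylation of the cyclic enone (Pd(O2CCF3)2, Ag2CO3, 5% DMSO–DMF, 120 °C). The carboxylate fixes the site of palladation, and the ortho,ortho'-dimethoxy pattern is the one that loses CO2 most readily.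
   - The fallback comes back to the route at 11.

2. Step 2. The hindered, basic aryllithium may deprotonate the Weinreb amide instead of adding to it, which would return 2 after work-up; lithiation may also be incomplete. The fallback sets out from 2:
   - Compound 2 is lithiated as before to 4, which is trapped at −78 °C with acetaldehyde to give racemic 1-[2,3-dimethoxy-6-(methoxymethoxy)phenyl]ethan-1-ol F3.
   - Dess–Martin oxidation of F3 should give ketone 5, now isolated, and acetal cleavage (HCl, MeOH, 50 °C) should give 6.
   - The fallback comes back to the route at 6.

3. Step 1. The chloromethyl ether may hydrolyse before O-alkylation is complete, or the acetal may be partly lost during isolation, leaving free phenol that would consume the organolithium in step 2. The fallback sets out from 1 and changes the directing group and the way it is attached (acid-catalysed addition to an enol ether instead of alkylation):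
   - Compound 1 with 3,4-dihydro-2H-pyran and PPTS (CH2Cl2, rt) should give racemic 2-(3,4-dimethoxyphenoxy)oxane F4.
   - n-BuLi (THF, 0 °C → rt) should lithiate F4 between the two oxygen substituents to [2,3-dimethoxy-6-(oxan-2-yloxy)phenyl]lithium F5.
   - Acylation of F5 with 3 should give 1-[2,3-dimethoxy-6-(oxan-2-yloxy)phenyl]ethan-1-one F6, and HCl in MeOH should remove the acetal.
   - The fallback comes back to the route at 6.

**Further compounds**

F1 | step 3 | (2,3,5,6-tetramethoxyphenyl)lithium | [Li]c1c(OC)c(OC)cc(OC)c1OC
F2 | step 3 | 2,3,5,6-tetramethoxybenzoic acid | COc1cc(OC)c(OC)c(C(=O)O)c1OC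
F3 | step 2 | 1-[2,3-dimethoxy-6-(methoxymethoxy)phenyl]ethan-1-ol (racemic) | CC(O)c1c(OCOC)ccc(OC)c1OC
F4 | step 1 | 2-(3,4-dimethoxyphenoxy)oxane (racemic) | COc1ccc(OC2CCCCO2)cc1OC
F5 | step 1 | [2,3-dimethoxy-6-(oxan-2-yloxy)phenyl]lithium (racemic) | [Li]c1c(OC2CCCCO2)ccc(OC)c1OC
F6 | step 1 | 1-[2,3-dimethoxy-6-(oxan-2-yloxy)phenyl]ethan-1-one (racemic) | CC(=O)c1c(OC2CCCCO2)ccc(OC)c1OC
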